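## The problem

2,5,6-Tribromo-1-methylgramine (17) is an achiral, fully aromatic indole, so no stereocentre has to be set; the whole difficulty is the placement of five substituents at defined ring atoms. Ring A must carry bromine at C5 and C6 while C4 and C7 stay free. Neither bromination of a finished indole nor a ring-B closure onto a 3,4-dibromoarene, which has two different ortho positions, guarantees that pattern. Ring B is fully substituted (N1–Me, C2–Br, C3–CH2NMe2), and C2 can only be halogenated cleanly if C3 is already occupied by a group that steers reagents to C2. The gramine unit is the fragile part: the benzylic tertiary amine is oxidised and quaternised by bromine and by alkylating agents, and it becomes a leaving group once the nitrogen is charged, so it has to be made last. Once C–Br bonds are present, alkyllithiums, dissolving metals and hydrogenation are excluded, which limits the late steps to amide bases, electrophilic halogen and aluminium hydrides. The feature that opens the chosen route is the local symmetry of the C4–C5–C6–C7 edge of ring A (H, Br, Br, H). These four atoms can be taken apart into the two CH termini of a diene anchored on C3a and C7a of a preformed pyrrole and the two carbons of a symmetric alkyne, whose identical silyl groups are later exchanged for bromine at the carbons they occupy. A methoxycarbonyl group at C3 is carried throughout as the latent side-chain carbon, as blocking group for C3 and as director for metalation at C2.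

## Retrosynthesis

**Side chain, 17 back to 14.** The exocyclic C–N bond is cut first, so that the amine appears only in the last operation. The precursor is the indol-3-ylmethanol 15, itself the reduction product of methyl 2,5,6-tribromo-1-methylindole-3-carboxylate 14. The neighbouring cut, a Mannich disconnection of the C3–CH2 bond, would require a 2,5,6-tribromoindole with a free and strongly deactivated C3, and it would leave no handle for C2 bromination. The forward steps need a hydride that leaves three C–Br bonds alone, and an amination that captures an easily ionised benzylic electrophile.

**C2–Br, 14 back to 12.** The C2–Br bond is cut to C2–H, giving methyl 5,6-dibromo-1-methylindole-3-carboxylate 12. Electrophilic bromine does not attack C2 of an indole-3-carboxylate, so the bond is best made through the C2 anion, which the adjacent ester and the ring nitrogen both favour. The forward step needs a base that deprotonates C2 without exchanging the ring-A bromines.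

**Ring-A bromines, 12 back to 11.** Both C–Br bonds of ring A are cut back to C–Si, giving the bis-silyl indole 11. Ipso-substitution puts bromine exactly where silicon stood, and for an indole-3-carboxylate these are also the positions that bromine prefers on its own, so the two controls reinforce each other. Compound 11 carries no halogen and comes directly from the ring-forming step.

**Ring A, 11 back to 8 and 9 (key disconnection).** The C4–C5 and C6–C7 bonds are cut together. This gives the quinoid pyrano[3,4-b]pyrrol-5-one 8, whose CH termini become C4 and C7, and bis(trimethylsilyl)acetylene 9, whose carbons become C5 and C6; the lactone bridge leaves as CO2. Against ring-B-forming cuts from dibromoarenes, this cut has no regiochemical choice to make, because the alkyne is symmetric. Compound 8 is a ten-carbon bicycle without halogen. The forward reaction asks only for thermal reactivity towards a hindered alkyne.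

**Pyranone, 8 back to 6.** The O6–C7 bond of the lactone is cut, which shows 8 to be the anhydro form of the formyl acid 7. Acid 7 comes from the formyl diester 6 by hydrolysis of the side-chain ester alone. The forward steps rely on the large reactivity gap between an alkyl acetate ester and a pyrrole-3-carboxylate, and on cyclodehydration of an ortho-formyl arylacetic acid.

**Formyl and N-methyl groups, 6 back to 3.** The formyl C–C bond is cut to give the N-methylpyrrole diester 4, and the N–CH3 bond to give the N–H pyrrole 3. Formylation must go to the α-position next to the acetate arm; that is the position a 3-acylpyrrole offers, because it is remote from the ester and activated by the alkyl group.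

**Pyrrole, 3 back to 1 and 2.** The pyrrole ring is opened at C2–C3 and C4–C5 into dimethyl glutaconate 1 and tosylmethyl isocyanide 2. The acceptor delivers the 3-ester and the 4-acetate arm in the right relationship, and both reagents are commercial.

## Roads not taken

**Alternative 1:** The cut is the C3–C3a bond. An α-xanthyl N-methylanilide A1, made from an aniline that already carries both bromines, would be heated with a stoichiometric diacyl peroxide. The carbamoylmethyl radical then closes ring B onto an ortho carbon to give 5,6-dibromo-1-methylindolin-2-one A2.
- Merits: the bromines are bought, not installed. The lactam carbonyl of A2 is a direct precursor of C2–Br and of the C3 formyl carbon through a Vilsmeier halo-formylation, so the target could be reached in about five or six steps. On step count this road is better than the chosen plan.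
- Weak points: the radical can attack either of two different ortho carbons, so the 4,5-dibromo isomer A3 is expected beside A2; attack between nitrogen and bromine is hindered, but not excluded. The two dibromo lactams would have to be separated. The closure also needs the reactive amide rotamer and a full equivalent of oxidant.
- Comparison: the chosen plan sets against the shorter sequence the fact that no regioisomer can form at any stage, and that 11 is a branching point for other 5,6-disubstituted analogues.

**Alternative 2:** The cut is C3a–C4 and C7–C7a. 3,4-Dibromothiophene 1,1-dioxide A4 would add to the enecarbamate A5 and the adduct would extrude SO2, giving the cis-fused dibromodiene A6.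
- Merits: like the chosen plan it is a cycloaddition–extrusion annulation in which symmetry fixes the bromine positions. It places the bromines directly, with no silyl-to-bromine exchange, and it should run at lower temperature; in these respects it is as good or better.
- Weak points: A6 is at the wrong oxidation level in both rings. It has two sp3 ring-fusion stereocentres that are made only to be destroyed, no C2=C3 bond, nothing at C3 and a carbamate where the methyl belongs. Four hydrogens have to be removed without touching the vinylic bromides; then the protecting group is exchanged, C3 aminomethylated and C2 brominated on a ring that by then carries either a free C3 or an electrophile-sensitive gramine. A4 itself is prone to self-dimerisation.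
- Comparison: the chosen plan arrives at an aromatic indole with the C3 carbon in place directly from the key step, which outweighs the milder conditions of this road.

**Alternative 3:** The cut is the N1–C7a bond. Thermolysis of the azidocinnamate A7 would expel N2, and the vinyl nitrene would insert into an ortho C–H bond to give methyl 5,6-dibromo-1H-indole-2-carboxylate A8.
- Merits: the indole nucleus with both ring-A bromines is reached in two steps from an aromatic aldehyde, faster than in the chosen plan, and the thermolysis is dependable.
- Weak points: the two ortho C–H bonds differ, so the 6,7-dibromo isomer A9 is expected as well. The C2 ester is only a stand-in for bromine and must be removed by hydrolysis and decarboxylative bromination while C3 is free or carries the amine. N-Methylation and aminomethylation of an acceptor-substituted indole add further steps, and an azide has to be handled on scale.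
- Comparison: the chosen plan spends more steps before the benzene ring exists. In return its ester sits at C3, where its carbon stays in the target, and it directs the C2 bromination instead of having to be exchanged for it.

Key step: step 6

Assumption: pyranone 8 is taken to be isolable, as its 7-alkyl and indole-fused relatives are; a telescoped variant is given with the risks.

## Route

Step 1
Reactants: 1 dimethyl glutaconate; 2 tosylmethyl isocyanide
Product: 3 methyl 4-(2-methoxy-2-oxoethyl)-1H-pyrrole-3-carboxylate
Conditions: NaH (2.1 equiv), Et2O/DMSO, 0 °C → rt (1 and 2 added together, slowly)
Reagents that add atoms: none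
Why: Van Leusen pyrrole synthesis: the anion of 2 adds to the β-carbon of the enoate, the ester enolate closes onto the isocyanide carbon, and loss of sulfinate with tautomerisation gives the 3,4-disubstituted pyrrole; double-bond migration in 1 regenerates the same diester, so its acidic CH2 cannot cause a regiochemical error, and slow addition to the base keeps conjugate addition ahead of self-condensation.

Step 2
Reactants: 3 methyl 4-(2-methoxy-2-oxoethyl)-1H-pyrrole-3-carboxylate
Product: 4 methyl 4-(2-methoxy-2-oxoethyl)-1-methylpyrrole-3-carboxylate
Conditions: Cs2CO3, MeI, DMF, rt
Reagents that add atoms: iodomethane, CI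
Why: N-Alkylation of a pyrrolide: the N–H, acidified by the 3-ester, is the only site a carbonate base deprotonates, and the anion is methylated at nitrogen in a dipolar aprotic solvent; the acetate CH2 is too weakly acidic to compete.

Step 3
Reactants: 4 methyl 4-(2-methoxy-2-oxoethyl)-1-methylpyrrole-3-carboxylate
Product: 6 methyl 5-formyl-4-(2-methoxy-2-oxoethyl)-1-methylpyrrole-3-carboxylate, via Vilsmeier iminium salt 5 (not isolated)
Conditions: POCl3, DMF, ClCH2CH2Cl, 0 → 70 °C; then aq NaOAc, 70 °C
Reagents that add atoms: N,N-dimethylformamide, CN(C)C=O; water, O
Why: Vilsmeier–Haack formylation: in a 3-acylpyrrole the α-position remote from the ester reacts, because attack there keeps positive charge off the ester-bearing carbon, and here that position is also activated by the neighbouring alkyl arm; the iminium salt 5 is hydrolysed on buffered work-up.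

Step 4
Reactants: 6 methyl 5-formyl-4-(2-methoxy-2-oxoethyl)-1-methylpyrrole-3-carboxylate
Product: 7 2-[2-formyl-4-(methoxycarbonyl)-1-methylpyrrol-3-yl]acetic acid
Conditions: LiOH (1.05 equiv), THF/H2O, 0 °C; then 1 M HCl to pH 3
Reagents that add atoms: lithium hydroxide, [Li+].[OH-]
Why: Chemoselective saponification: the unhindered alkyl acetate ester is far more electrophilic than the pyrrole-3-carboxylate, a vinylogous carbamate, so one equivalent of cold hydroxide should cleave only the side-chain ester; the pyrrole aldehyde, a vinylogous formamide, has no α-hydrogen and tolerates brief cold base.

Step 5
Reactants: 7 2-[2-formyl-4-(methoxycarbonyl)-1-methylpyrrol-3-yl]acetic acid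
Product: 8 methyl 1-methyl-5-oxo-1,5-dihydropyrano[3,4-b]pyrrole-3-carboxylate
Conditions: Ac2O, 90 °C; then evaporation in vacuo, product kept dry
Reagents that add atoms: none
Why: Cyclodehydration of an ortho-formyl arylacetic acid to a fused 2-pyranone, as in the generation of 2-benzopyran-3-ones: the mixed anhydride is attacked by the nucleophilic aldehyde oxygen, and loss of a C4 proton from the nitrogen-stabilised cation gives the quinoid lactone; conjugation of the pyrrole nitrogen with the lactone is expected to make 8 isolable, unlike the carbocyclic parent.

Step 6
Reactants: 8 methyl 1-methyl-5-oxo-1,5-dihydropyrano[3,4-b]pyrrole-3-carboxylate; 9 bis(trimethylsilyl)acetylene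
Product: 11 methyl 1-methyl-5,6-bis(trimethylsilyl)indole-3-carboxylate, via bridged lactone cycloadduct 10 (not isolated)
Conditions: 9 (10 equiv), PhBr, sealed tube, 160 °C
Reagents that add atoms: none
Why: Thermal Diels–Alder reaction of a fused 2-pyranone with an alkyne followed by retro-[4+2] loss of CO2, the reaction type known for pyrano[3,4-b]pyrrol-5-ones and pyrano[3,4-b]indol-3-ones with alkynes and for 2-pyranone itself with 9. The diene of 8 is the quinoid unit C4=C3a–C7a=C7; 9 adds suprafacially across the two CH termini, forming C4–C5 and C6–C7 in one concerted step and giving the bicyclo[2.2.2] lactone 10. Cycloreversion of 10 expels the C5(=O)–O6 bridge as CO2 and leaves ring A as a benzene ring, so ring A is closed by intermolecular [4+2] annulation and not by cyclisation of a chain. The driving force is the gain of pyrrole aromaticity in the first stage and of benzene aromaticity in the second, which is why such quinoid pyranones react well below the temperatures simple 2-pyranones need. No stereocentre survives, since the two bridgehead centres of racemic 10 are erased when CO2 leaves. Regioselectivity does not arise because 9 is symmetric, so the silyl groups necessarily end on C5 and C6. The only selectivity required is cycloaddition ahead of self-dimerisation of 8, which the large excess of alkyne is meant to secure, helped by the C3 ester lowering the diene LUMO towards the HOMO of the silyl alkyne.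

Step 7
Reactants: 11 methyl 1-methyl-5,6-bis(trimethylsilyl)indole-3-carboxylate
Product: 12 methyl 5,6-dibromo-1-methylindole-3-carboxylate
Conditions: Br2 (2.2 equiv), CH2Cl2, 0 °C → rt; aq Na2S2O3
Reagents that add atoms: bromine, BrBr
Why: Electrophilic ipso-bromodesilylation: each C–Si bond stabilises the cationic σ-complex and bromide removes silicon, so bromine enters only where silicon stood; relief of strain between the two ortho silyl groups speeds the first exchange, C5 and C6 are also the positions this indole ester brominates at by itself, and C2 is deactivated by the ester.

Step 8
Reactants: 12 methyl 5,6-dibromo-1-methylindole-3-carboxylate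
Product: 14 methyl 2,5,6-tribromo-1-methylindole-3-carboxylate, via 2-lithioindole 13 (not isolated)
Conditions: LiN(iPr)2 (LDA, 1.1 equiv), THF, −78 °C, short metalation; then BrCCl2CCl2Br, −78 °C → rt
Reagents that add atoms: 1,2-dibromo-1,1,2,2-tetrachloroethane, BrC(Cl)(Cl)C(Cl)(Cl)Br
Why: Directed ortho-metalation: C2–H is the most acidic proton (α to nitrogen and ortho to the coordinating ester), a lithium amide does not undergo bromine–lithium exchange at C5 or C6, and the aryllithium 13 is brominated by the positive-halogen donor with loss of tetrachloroethene.

Step 9
Reactants: 14 methyl 2,5,6-tribromo-1-methylindole-3-carboxylate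
Product: 15 (2,5,6-tribromo-1-methylindol-3-yl)methanol
Conditions: iBu2AlH (DIBAL-H, 2.5 equiv), CH2Cl2, −78 → 0 °C; aq potassium sodium tartrate
Reagents that add atoms: none
Why: Hydride reduction of an ester to the primary alcohol; iBu2AlH at low temperature leaves aryl bromides untouched, and the cold, non-acidic work-up avoids ionisation of the indol-3-ylmethyl alkoxide, which would lead to over-reduction to the 3-methylindole.

Step 10
Reactants: 15 (2,5,6-tribromo-1-methylindol-3-yl)methanol
Product: 17 2,5,6-tribromo-1-methylgramine [1-(2,5,6-tribromo-1-methylindol-3-yl)-N,N-dimethylmethanamine], via mesylate 16 (not isolated)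
Conditions: MsCl, iPr2NEt, CH2Cl2, −20 °C; then Me2NH (2 M in THF, excess), −20 °C → rt
Reagents that add atoms: dimethylamine, CNC
Why: Sulfonylation of a benzylic-type alcohol followed by amine displacement; the indol-3-ylmethyl sulfonate 16 ionises readily to a nitrogen-stabilised cation (SN1-like), which excess dimethylamine captures at the exocyclic carbon; the hindered tertiary base cannot compete as a nucleophile, and with C2 and C3 substituted no diindolylmethane can form.

## Compound list

1 | dimethyl glutaconate [dimethyl (E)-pent-2-enedioate] | COC(=O)/C=C/CC(=O)OC | starting material
2 | tosylmethyl isocyanide | Cc1ccc(S(=O)(=O)C[N+]#[C-])cc1 | starting material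
3 | methyl 4-(2-methoxy-2-oxoethyl)-1H-pyrrole-3-carboxylate | COC(=O)Cc1c[nH]cc1C(=O)OC | intermediate
4 | methyl 4-(2-methoxy-2-oxoethyl)-1-methylpyrrole-3-carboxylate | COC(=O)Cc1cn(C)cc1C(=O)OC | intermediate
5 | Vilsmeier iminium salt: [3-(2-methoxy-2-oxoethyl)-4-(methoxycarbonyl)-1-methylpyrrol-2-yl]methylidene-dimethyliminium dichlorophosphate | COC(=O)Cc1c(C=[N+](C)C)n(C)cc1C(=O)OC.[O-]P(=O)(Cl)Cl | intermediate (not isolated)
6 | methyl 5-formyl-4-(2-methoxy-2-oxoethyl)-1-methylpyrrole-3-carboxylate | COC(=O)Cc1c(C=O)n(C)cc1C(=O)OC | intermediate
7 | 2-[2-formyl-4-(methoxycarbonyl)-1-methylpyrrol-3-yl]acetic acid | OC(=O)Cc1c(C=O)n(C)cc1C(=O)OC | intermediate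
8 | methyl 1-methyl-5-oxo-1,5-dihydropyrano[3,4-b]pyrrole-3-carboxylate | CN1C=C(C(=O)OC)C2=CC(=O)OC=C12 | intermediate
9 | bis(trimethylsilyl)acetylene | C[Si](C)(C)C#C[Si](C)(C)C | starting material
10 | bridged lactone cycloadduct (racemic): C4 and C7 of 8 joined by the new C(SiMe3)=C(SiMe3) bridge and still spanned by the C5(=O)–O6 lactone bridge, pyrrole ring aromatic | COC(=O)c1cn(C)c2c1[C@@H]1C(=O)O[C@H]2C([Si](C)(C)C)=C1[Si](C)(C)C | intermediate (not isolated)
11 | methyl 1-methyl-5,6-bis(trimethylsilyl)indole-3-carboxylate | COC(=O)c1cn(C)c2cc([Si](C)(C)C)c([Si](C)(C)C)cc12 | intermediate
12 | methyl 5,6-dibromo-1-methylindole-3-carboxylate | COC(=O)c1cn(C)c2cc(Br)c(Br)cc12 | intermediate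
13 | methyl 5,6-dibromo-2-lithio-1-methylindole-3-carboxylate | COC(=O)c1c([Li])n(C)c2cc(Br)c(Br)cc12 | intermediate (not isolated)
14 | methyl 2,5,6-tribromo-1-methylindole-3-carboxylate | COC(=O)c1c(Br)n(C)c2cc(Br)c(Br)cc12 | intermediate
15 | (2,5,6-tribromo-1-methylindol-3-yl)methanol | OCc1c(Br)n(C)c2cc(Br)c(Br)cc12 | intermediate
16 | (2,5,6-tribromo-1-methylindol-3-yl)methyl methanesulfonate | CS(=O)(=O)OCc1c(Br)n(C)c2cc(Br)c(Br)cc12 | intermediate (not isolated)
17 | 2,5,6-tribromo-1-methylgramine | CN(C)Cc1c(Br)n(C)c2cc(Br)c(Br)cc12 | target

## Step count and risks

Total step count: 10. Longest linear sequence: 10 steps (from 1 and 2 to 17).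

**Step 6 (key step).** The cycloaddition may be slow, because the alkyne carries two bulky silyl groups and no activating substituent. This would leave time for self-dimerisation or thermal breakdown of the quinoid diene; traces of acid at 160 °C could also cause protodesilylation.
Fallback: one silicon and the innate selectivity of the ring replace the two silicons. Setting out from 8, cycloaddition with the less hindered ethynyltrimethylsilane (sealed tube, PhCl, 140 °C) should give a mixture of methyl 1-methyl-5-(trimethylsilyl)indole-3-carboxylate F1 and methyl 1-methyl-6-(trimethylsilyl)indole-3-carboxylate F2. The unseparated mixture is treated with Br2 in AcOH. Ipso-substitution at the silyl carbon and electrophilic bromination at the neighbouring free position (C6 or C5, the positions an indole-3-carboxylate brominates at) should make both isomers converge on 12, where the route is rejoined.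

**Step 5.** The quinoid pyranone may dimerise by self-cycloaddition, or be reopened by moisture, while it is concentrated and stored.
Fallback: the diene is not isolated. Setting out from 7, dehydration with N,N'-diisopropylcarbodiimide (which leaves no acid beside the arylsilane) is run in hot PhBr in the presence of a large excess of 9, so that 8 is trapped as it forms. The route is rejoined at 11.

**Step 8.** The amide base may also deprotonate next to the ring-A bromines (C4–H or C7–H); loss of LiBr to an aryne or migration of bromine would follow.
Fallback: the order of the two halogenations is reversed, so that no aryl bromide is present when the base is used. Setting out from 11, C2 lithiation and bromination under the conditions of step 8 should give methyl 2-bromo-1-methyl-5,6-bis(trimethylsilyl)indole-3-carboxylate F3. Br2 in CH2Cl2 then exchanges both silyl groups and the route is rejoined at 14.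

**Step 10.** The product amine may compete with dimethylamine for the cationic electrophile, giving quaternary ammonium salts, or the alcohol may ionise and oligomerise before it is activated.
Fallback: the C–N bond is made at a carbonyl carbon instead of through a cation. Setting out from 15, oxidation with MnO2 (CH2Cl2, rt) should give 2,5,6-tribromo-1-methylindole-3-carbaldehyde F4. Reductive amination with Me2NH and NaBH(OAc)3 (ClCH2CH2Cl, AcOH, rt) then rejoins the route at 17.

## Further compounds

F0 | step 5 | none | none
F1 | step 6 | methyl 1-methyl-5-(trimethylsilyl)indole-3-carboxylate | COC(=O)c1cn(C)c2ccc([Si](C)(C)C)cc12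
F2 | step 6 | methyl 1-methyl-6-(trimethylsilyl)indole-3-carboxylate | COC(=O)c1cn(C)c2cc([Si](C)(C)C)ccc12
F3 | step 8 | methyl 2-bromo-1-methyl-5,6-bis(trimethylsilyl)indole-3-carboxylate | COC(=O)c1c(Br)n(C)c2cc([Si](C)(C)C)c([Si](C)(C)C)cc12
F4 | step 10 | 2,5,6-tribromo-1-methylindole-3-carbaldehyde | O=Cc1c(Br)n(C)c2cc(Br)c(Br)cc12
A1 | alternative 1 | S-[2-[(3,4-dibromophenyl)(methyl)amino]-2-oxoethyl] O-ethyl carbonodithioate | CCOC(=S)SCC(=O)N(C)c1ccc(Br)c(Br)c1
A2 | alternative 1 | 5,6-dibromo-1-methylindolin-2-one | CN1C(=O)Cc2cc(Br)c(Br)cc21
A3 | alternative 1 | 4,5-dibromo-1-methylindolin-2-one | CN1C(=O)Cc2c(Br)c(Br)ccc21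
A4 | alternative 2 | 3,4-dibromothiophene 1,1-dioxide | O=S1(=O)C=C(Br)C(Br)=C1
A5 | alternative 2 | tert-butyl 2,3-dihydro-1H-pyrrole-1-carboxylate | CC(C)(C)OC(=O)N1CCC=C1
A6 | alternative 2 | tert-butyl cis-5,6-dibromo-2,3,3a,7a-tetrahydroindole-1-carboxylate (racemic) | CC(C)(C)OC(=O)N1CC[C@H]2C=C(Br)C(Br)=C[C@@H]12
A7 | alternative 3 | methyl (Z)-2-azido-3-(3,4-dibromophenyl)acrylate | COC(=O)/C(N=[N+]=[N-])=C/c1ccc(Br)c(Br)c1
A8 | alternative 3 | methyl 5,6-dibromo-1H-indole-2-carboxylate | COC(=O)c1cc2cc(Br)c(Br)cc2[nH]1
A9 | alternative 3 | methyl 6,7-dibromo-1H-indole-2-carboxylate | COC(=O)c1cc2ccc(Br)c(Br)c2[nH]1
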